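**Retrosynthetic overview**
- The strategy rests on ring A (C4a, C5, C6, C7, C8, C8a): a hexasubstituted benzene whose oxygens on C5, C7 and C8a alternate with three different carbon groups (the C4 carbonyl on C4a, the (E)-3-methylbut-1-enyl group on C6, prenyl on C8), so the three oxygens must be told apart.
- Last disconnections: the four MOM ethers, then the C2–C1' bond, made with control of C2 (S) by rhodium-catalysed asymmetric conjugate addition of a 2,4-bis(MOM-oxy)phenylboronic acid (from 4-bromoresorcinol) to a chromone.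
- Ring C (O1–C2 bond) comes from an o-hydroxyaryl enaminone; its acetyl group is placed on C4a by directed ortho-lithiation; the C6 alkene comes from an alkyne by trans-hydrosilylation/protodesilylation.
- Ring A comes from a 2-alkynyl-3-ethoxycyclobutenone and a prenyl-bearing siloxyalkyne by thermal benzannulation (C8–C8a and C6–C7 bonds), which delivers O1 as free phenol, O7 as silyl ether and O5 as ethyl ether.
- Ring order: A (step 5), then C (step 9); ring B is bought and attached in step 15.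

Key step: step 5

Assumption: the sense of induction of the Rh/MeO-F12-BIPHEP catalyst is taken as (S)-ligand giving attack on the Re face of C2 (2S); this is to be confirmed on a simple chromone, and the antipodal ligand is used if the sense is the reverse.

Step 1
Reactants: 1 3-ethoxycyclobut-2-en-1-one
Product: 2 3-ethoxy-2-iodocyclobut-2-en-1-one
Conditions: NIS, MeCN, 0 °C to rt, dark
Reagents that add atoms: N-iodosuccinimide, O=C1CCC(=O)N1I
Why: Electrophilic α-iodination of a vinylogous ester, whose C2 is the nucleophilic enol-ether carbon and whose enone is restored by loss of the C2 proton.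

Step 2
Reactants: 2 3-ethoxy-2-iodocyclobut-2-en-1-one; 3 3-methylbut-1-yne
Product: 4 3-ethoxy-2-(3-methylbut-1-yn-1-yl)cyclobut-2-en-1-one
Conditions: PdCl2(PPh3)2 (cat.), CuI (cat.), i-Pr2NEt, THF, 0 °C to rt, sealed vessel
Reagents that add atoms: none
Why: Sonogashira coupling of an α-iodoenone, a fast oxidative-addition partner, with the terminal alkyne, the hindered tertiary amine being unable to displace the ethoxy group of the vinylogous ester.

Step 3
Reactants: 5 4-methylpent-3-enoic acid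
Product: 6 methyl 4-methylpent-3-enoate
Conditions: MeI, K2CO3, DMF, rt
Reagents that add atoms: iodomethane, CI
Why: Carboxylate O-alkylation (SN2) under non-acidic conditions avoids the acid-catalysed lactonisation and double-bond migration to which this β,γ-unsaturated acid is prone.

Step 4
Reactants: 6 methyl 4-methylpent-3-enoate
Product: 9 triisopropyl[(5-methylhex-4-en-1-yn-1-yl)oxy]silane, via dibromo enolate 7 (not isolated), via lithium ynolate 8 (not isolated)
Conditions: CH2Br2, LiTMP, THF, −78 °C; then 6; then n-BuLi, −78 °C to rt; then TIPSCl, −78 to 0 °C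
Reagents that add atoms: dibromomethane, BrCBr; chlorotriisopropylsilane, CC(C)[Si](Cl)(C(C)C)C(C)C
Why: Kowalski ester homologation stopped at the ynolate stage, in which LiCHBr2 adds to the ester to give the dibromo enolate, bromine–lithium exchange and 1,2-shift of the prenyl group give the ynolate, and the bulky silyl chloride traps it on oxygen.

Step 5
Reactants: 4 3-ethoxy-2-(3-methylbut-1-yn-1-yl)cyclobut-2-en-1-one; 9 triisopropyl[(5-methylhex-4-en-1-yn-1-yl)oxy]silane
Product: 14 5-ethoxy-4-(3-methylbut-1-yn-1-yl)-2-(3-methylbut-2-en-1-yl)-3-(triisopropylsilyloxy)phenol, via vinylketene 10 (not isolated), via vinylcyclobutenone 11 (not isolated), via dienylketene 12 (not isolated), via cyclohexadienone 13 (not isolated)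
Conditions: toluene, 80 °C then 110 °C, sealed tube, 9 in slight excess
Reagents that add atoms: none
Why: Heating opens 4 by 4π-electrocyclic cleavage of its C(=O)–CH2 bond to the vinylketene, whose ketene C=C undergoes a polar [2+2] cycloaddition with the siloxyalkyne in which the nucleophilic, prenylmethyl-bearing alkyne carbon bonds to the ketene carbonyl carbon (C8–C8a) and the silyloxy-bearing carbon to the alkynyl-substituted ketene carbon (C6–C7), giving the 4-vinylcyclobutenone. This opens by a second, reversible 4π-electrocyclic step to the dienylketene, and ring A closes by thermal 6π-electrocyclisation (bond C4a–C8a) to the cyclohexa-2,4-dienone, which tautomerises to the phenol. The closest known reaction type is the Danheiser benzannulation of cyclobutenones with trialkylsilyloxyalkynes to monosilylated resorcinols. No stereocentre is formed. The step needs a single regiochemical outcome, and the polarity of the ketene–ynol ether [2+2] secures it: prenyl ends between the free phenol (future O1) and the silyl ether (O7), the alkynyl group between the silyl ether and the ethoxy group (O5), and the only ring hydrogen at C4a. The C6 chain is carried as an alkyne so that it cannot enter the 6π closure as an alkenyl group could, and the trisubstituted prenyl alkene is far less reactive toward the ketene than the electron-rich ynol ether.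

Step 6
Reactants: 14 5-ethoxy-4-(3-methylbut-1-yn-1-yl)-2-(3-methylbut-2-en-1-yl)-3-(triisopropylsilyloxy)phenol
Product: 15 [3-ethoxy-5-(methoxymethoxy)-2-(3-methylbut-1-yn-1-yl)-6-(3-methylbut-2-en-1-yl)phenoxy]triisopropylsilane
Conditions: MOMCl, i-Pr2NEt, CH2Cl2, 0 °C to rt
Reagents that add atoms: chloromethyl methyl ether, COCCl
Why: O-Alkylation of the phenol with MOMCl protects O1 and installs the directing group for the next step, while the hindered TIPS ether is inert to amine base.

Step 7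
Reactants: 15 [3-ethoxy-5-(methoxymethoxy)-2-(3-methylbut-1-yn-1-yl)-6-(3-methylbut-2-en-1-yl)phenoxy]triisopropylsilane
Product: 17 1-[2-ethoxy-6-(methoxymethoxy)-3-(3-methylbut-1-yn-1-yl)-5-(3-methylbut-2-en-1-yl)-4-(triisopropylsilyloxy)phenyl]ethan-1-one, via aryllithium 16 (not isolated)
Conditions: n-BuLi, TMEDA, THF, −20 to 0 °C; then MeC(O)N(OMe)Me, −78 °C to rt; aq. NH4Cl
Reagents that add atoms: N-methoxy-N-methylacetamide, CC(=O)N(C)OC
Why: Directed ortho-metalation at the only ring C–H, which lies between the cooperating OMOM and OEt groups, followed by acylation with the Weinreb amide, whose chelated tetrahedral adduct prevents over-addition.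

Step 8
Reactants: 17 1-[2-ethoxy-6-(methoxymethoxy)-3-(3-methylbut-1-yn-1-yl)-5-(3-methylbut-2-en-1-yl)-4-(triisopropylsilyloxy)phenyl]ethan-1-one
Product: 18 (E)-3-(dimethylamino)-1-[2-ethoxy-6-(methoxymethoxy)-3-(3-methylbut-1-yn-1-yl)-5-(3-methylbut-2-en-1-yl)-4-(triisopropylsilyloxy)phenyl]prop-2-en-1-one
Conditions: DMF-DMA, toluene, 100 °C
Reagents that add atoms: N,N-dimethylformamide dimethyl acetal, COC(OC)N(C)C
Why: Enaminone formation by condensation of the methyl ketone with the amide acetal at its only enolisable position.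

Step 9
Reactants: 18 (E)-3-(dimethylamino)-1-[2-ethoxy-6-(methoxymethoxy)-3-(3-methylbut-1-yn-1-yl)-5-(3-methylbut-2-en-1-yl)-4-(triisopropylsilyloxy)phenyl]prop-2-en-1-one
Product: 19 5-ethoxy-6-(3-methylbut-1-yn-1-yl)-8-(3-methylbut-2-en-1-yl)-7-(triisopropylsilyloxy)-4H-chromen-4-one
Conditions: HCl (2 M aq.), MeOH, 40 °C
Reagents that add atoms: none
Why: Acid removes the MOM acetal activated by the ortho carbonyl, and the liberated O1–H adds to the enaminone β-carbon with loss of dimethylamine (addition–elimination closure of ring C to the chromone), the doubly ortho-flanked aryl TIPS ether being stable to dilute methanolic HCl.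

Step 10
Reactants: 19 5-ethoxy-6-(3-methylbut-1-yn-1-yl)-8-(3-methylbut-2-en-1-yl)-7-(triisopropylsilyloxy)-4H-chromen-4-one
Product: 21 5-ethoxy-7-hydroxy-6-[(E)-3-methylbut-1-en-1-yl]-8-(3-methylbut-2-en-1-yl)-4H-chromen-4-one, via vinylsilane 20 (not isolated)
Conditions: [Cp*Ru(MeCN)3]PF6 (cat.), (EtO)3SiH, CH2Cl2, 0 °C to rt; then CuI, TBAF, THF, rt
Reagents that add atoms: none
Why: Trost trans-hydrosilylation adds H and Si anti across the alkyne chemoselectively beside the alkenes, and Cu(I)/fluoride protodesilylation replaces silicon by hydrogen with retention, so either regioisomeric vinylsilane gives the (E)-alkene while the same fluoride cleaves the TIPS ether.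

Step 11
Reactants: 21 5-ethoxy-7-hydroxy-6-[(E)-3-methylbut-1-en-1-yl]-8-(3-methylbut-2-en-1-yl)-4H-chromen-4-one
Product: 22 5,7-dihydroxy-6-[(E)-3-methylbut-1-en-1-yl]-8-(3-methylbut-2-en-1-yl)-4H-chromen-4-one
Conditions: MgI2·OEt2, THF, 60 °C; aq. NH4Cl/Na2S2O3
Reagents that add atoms: none
Why: Chelation-controlled ether cleavage in which Mg(II) bridges the C4 carbonyl and the peri O5 and iodide removes the ethyl group by SN2, without Brønsted acid, so the prenyl and styrenyl alkenes are left alone and no stereocentre is yet present to be lost.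

Step 12
Reactants: 22 5,7-dihydroxy-6-[(E)-3-methylbut-1-en-1-yl]-8-(3-methylbut-2-en-1-yl)-4H-chromen-4-one
Product: 23 5,7-bis(methoxymethoxy)-6-[(E)-3-methylbut-1-en-1-yl]-8-(3-methylbut-2-en-1-yl)-4H-chromen-4-one
Conditions: NaH, MOMCl, DMF, 0 °C to rt
Reagents that add atoms: chloromethyl methyl ether, COCCl
Why: Double O-alkylation of the sodium phenoxides, the strong base being needed to break the O5–H···O=C4 hydrogen bond.

Step 13
Reactants: 24 4-bromoresorcinol
Product: 25 1-bromo-2,4-bis(methoxymethoxy)benzene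
Conditions: MOMCl, i-Pr2NEt, CH2Cl2, 0 °C to rt
Reagents that add atoms: chloromethyl methyl ether, COCCl
Why: Standard O-alkylation of both phenols to MOM ethers.

Step 14
Reactants: 25 1-bromo-2,4-bis(methoxymethoxy)benzene
Product: 28 [2,4-bis(methoxymethoxy)phenyl]boronic acid, via aryllithium 26 (not isolated), via lithium borate 27 (not isolated)
Conditions: n-BuLi, THF, −78 °C; then B(Oi-Pr)3, −78 °C to rt; aq. NH4Cl
Reagents that add atoms: triisopropyl borate, CC(C)OB(OC(C)C)OC(C)C; water, O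
Why: Bromine–lithium exchange, borylation of the chelation-stabilised aryllithium and mild hydrolysis of the borate give the boronic acid without loss of the MOM groups.

Step 15
Reactants: 23 5,7-bis(methoxymethoxy)-6-[(E)-3-methylbut-1-en-1-yl]-8-(3-methylbut-2-en-1-yl)-4H-chromen-4-one; 28 [2,4-bis(methoxymethoxy)phenyl]boronic acid
Product: 29 (2S)-2-[2,4-bis(methoxymethoxy)phenyl]-5,7-bis(methoxymethoxy)-6-[(E)-3-methylbut-1-en-1-yl]-8-(3-methylbut-2-en-1-yl)chroman-4-one
Conditions: Rh(I) catalyst preformed from [Rh(OH)(cod)]2 and (S)-MeO-F12-BIPHEP (cat.), 28 in excess, toluene/H2O, 40 °C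
Reagents that add atoms: none
Why: Hayashi–Miyaura rhodium-catalysed asymmetric 1,4-addition of an arylboronic acid to a chromone, in which the aryl–Rh species bearing the chiral bisphosphine inserts the C2=C3 bond from the Re face of C2 and so sets C2 as S, under neutral conditions that avoid base-induced ring opening of the flavanone.

Step 16
Reactants: 29 (2S)-2-[2,4-bis(methoxymethoxy)phenyl]-5,7-bis(methoxymethoxy)-6-[(E)-3-methylbut-1-en-1-yl]-8-(3-methylbut-2-en-1-yl)chroman-4-one
Product: 30 (2S)-2-(2,4-dihydroxyphenyl)-5,7-dihydroxy-6-[(E)-3-methylbut-1-en-1-yl]-8-(3-methylbut-2-en-1-yl)chroman-4-one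
Conditions: HCl (3 M aq.), MeOH, rt to 40 °C
Reagents that add atoms: none
Why: Acid-catalysed acetal cleavage of the four MOM ethers under mild methanolic HCl, a standard unmasking for prenylated flavanones that should avoid the basic conditions under which C2 epimerises by ring opening.

**Compound list**
1 | 3-ethoxycyclobut-2-en-1-one | CCOC1=CC(=O)C1 | starting material
2 | 3-ethoxy-2-iodocyclobut-2-en-1-one | CCOC1=C(I)C(=O)C1 | intermediate
3 | 3-methylbut-1-yne | CC(C)C#C | starting material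
4 | 3-ethoxy-2-(3-methylbut-1-yn-1-yl)cyclobut-2-en-1-one | CCOC1=C(C#CC(C)C)C(=O)C1 | intermediate
5 | 4-methylpent-3-enoic acid | CC(C)=CCC(=O)O | starting material
6 | methyl 4-methylpent-3-enoate | CC(C)=CCC(=O)OC | intermediate
7 | lithium 1,1-dibromo-5-methylhexa-1,4-dien-2-olate (not isolated) | [Li+].[O-]C(CC=C(C)C)=C(Br)Br | intermediate
8 | lithium 5-methylhex-4-en-1-yn-1-olate (not isolated) | [Li+].[O-]C#CCC=C(C)C | intermediate
9 | triisopropyl[(5-methylhex-4-en-1-yn-1-yl)oxy]silane | CC(C)=CCC#CO[Si](C(C)C)(C(C)C)C(C)C | intermediate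
10 | 3-ethoxy-2-(3-methylbut-1-yn-1-yl)buta-1,3-dien-1-one (not isolated) | CCOC(=C)C(C#CC(C)C)=C=O | intermediate
11 | 4-(1-ethoxyvinyl)-4-(3-methylbut-1-yn-1-yl)-2-(3-methylbut-2-en-1-yl)-3-(triisopropylsilyloxy)cyclobut-2-en-1-one, racemic (not isolated) | CCOC(=C)C1(C#CC(C)C)C(=O)C(CC=C(C)C)=C1O[Si](C(C)C)(C(C)C)C(C)C | intermediate
12 | (3E)-5-ethoxy-4-(3-methylbut-1-yn-1-yl)-2-(3-methylbut-2-en-1-yl)-3-(triisopropylsilyloxy)hexa-1,3,5-trien-1-one (not isolated) | O=C=C(CC=C(C)C)/C(O[Si](C(C)C)(C(C)C)C(C)C)=C(/C#CC(C)C)C(OCC)=C | intermediate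
13 | 5-ethoxy-4-(3-methylbut-1-yn-1-yl)-2-(3-methylbut-2-en-1-yl)-3-(triisopropylsilyloxy)cyclohexa-2,4-dien-1-one (not isolated) | O=C1CC(OCC)=C(C#CC(C)C)C(O[Si](C(C)C)(C(C)C)C(C)C)=C1CC=C(C)C | intermediate
14 | 5-ethoxy-4-(3-methylbut-1-yn-1-yl)-2-(3-methylbut-2-en-1-yl)-3-(triisopropylsilyloxy)phenol | CC(C)=CCc1c(O)cc(OCC)c(C#CC(C)C)c1O[Si](C(C)C)(C(C)C)C(C)C | intermediate
15 | [3-ethoxy-5-(methoxymethoxy)-2-(3-methylbut-1-yn-1-yl)-6-(3-methylbut-2-en-1-yl)phenoxy]triisopropylsilane | CC(C)=CCc1c(OCOC)cc(OCC)c(C#CC(C)C)c1O[Si](C(C)C)(C(C)C)C(C)C | intermediate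
16 | [2-ethoxy-6-(methoxymethoxy)-3-(3-methylbut-1-yn-1-yl)-5-(3-methylbut-2-en-1-yl)-4-(triisopropylsilyloxy)phenyl]lithium (not isolated) | [Li]c1c(OCC)c(C#CC(C)C)c(O[Si](C(C)C)(C(C)C)C(C)C)c(CC=C(C)C)c1OCOC | intermediate
17 | 1-[2-ethoxy-6-(methoxymethoxy)-3-(3-methylbut-1-yn-1-yl)-5-(3-methylbut-2-en-1-yl)-4-(triisopropylsilyloxy)phenyl]ethan-1-one | CC(=O)c1c(OCC)c(C#CC(C)C)c(O[Si](C(C)C)(C(C)C)C(C)C)c(CC=C(C)C)c1OCOC | intermediate
18 | (E)-3-(dimethylamino)-1-[2-ethoxy-6-(methoxymethoxy)-3-(3-methylbut-1-yn-1-yl)-5-(3-methylbut-2-en-1-yl)-4-(triisopropylsilyloxy)phenyl]prop-2-en-1-one | CN(C)/C=C/C(=O)c1c(OCC)c(C#CC(C)C)c(O[Si](C(C)C)(C(C)C)C(C)C)c(CC=C(C)C)c1OCOC | intermediate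
19 | 5-ethoxy-6-(3-methylbut-1-yn-1-yl)-8-(3-methylbut-2-en-1-yl)-7-(triisopropylsilyloxy)-4H-chromen-4-one | CCOc1c(C#CC(C)C)c(O[Si](C(C)C)(C(C)C)C(C)C)c(CC=C(C)C)c2occc(=O)c12 | intermediate
20 | 5-ethoxy-6-[(Z)-3-methyl-1-(triethoxysilyl)but-1-en-1-yl]-8-(3-methylbut-2-en-1-yl)-7-(triisopropylsilyloxy)-4H-chromen-4-one (not isolated; one regioisomer drawn, its regioisomer with silicon on the other alkene carbon converges on 21) | CCOc1c(/C(=C/C(C)C)[Si](OCC)(OCC)OCC)c(O[Si](C(C)C)(C(C)C)C(C)C)c(CC=C(C)C)c2occc(=O)c12 | intermediate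
21 | 5-ethoxy-7-hydroxy-6-[(E)-3-methylbut-1-en-1-yl]-8-(3-methylbut-2-en-1-yl)-4H-chromen-4-one | CCOc1c(/C=C/C(C)C)c(O)c(CC=C(C)C)c2occc(=O)c12 | intermediate
22 | 5,7-dihydroxy-6-[(E)-3-methylbut-1-en-1-yl]-8-(3-methylbut-2-en-1-yl)-4H-chromen-4-one | Oc1c(/C=C/C(C)C)c(O)c(CC=C(C)C)c2occc(=O)c12 | intermediate
23 | 5,7-bis(methoxymethoxy)-6-[(E)-3-methylbut-1-en-1-yl]-8-(3-methylbut-2-en-1-yl)-4H-chromen-4-one | COCOc1c(/C=C/C(C)C)c(OCOC)c(CC=C(C)C)c2occc(=O)c12 | intermediate
24 | 4-bromoresorcinol | Oc1ccc(Br)c(O)c1 | starting material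
25 | 1-bromo-2,4-bis(methoxymethoxy)benzene | COCOc1ccc(Br)c(OCOC)c1 | intermediate
26 | [2,4-bis(methoxymethoxy)phenyl]lithium (not isolated) | [Li]c1ccc(OCOC)cc1OCOC | intermediate
27 | lithium [2,4-bis(methoxymethoxy)phenyl]tri(propan-2-yloxy)borate (not isolated) | [Li+].CC(C)O[B-](OC(C)C)(OC(C)C)c1ccc(OCOC)cc1OCOC | intermediate
28 | [2,4-bis(methoxymethoxy)phenyl]boronic acid | OB(O)c1ccc(OCOC)cc1OCOC | intermediate
29 | (2S)-2-[2,4-bis(methoxymethoxy)phenyl]-5,7-bis(methoxymethoxy)-6-[(E)-3-methylbut-1-en-1-yl]-8-(3-methylbut-2-en-1-yl)chroman-4-one | CC(C)=CCc1c(OCOC)c(/C=C/C(C)C)c(OCOC)c2c1O[C@H](c1ccc(OCOC)cc1OCOC)CC2=O | intermediate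
30 | (2S)-2-(2,4-dihydroxyphenyl)-5,7-dihydroxy-6-[(E)-3-methylbut-1-en-1-yl]-8-(3-methylbut-2-en-1-yl)chroman-4-one | CC(C)=CCc1c(O)c(/C=C/C(C)C)c(O)c2c1O[C@H](c1ccc(O)cc1O)CC2=O | target

**Step count**
Total: 16 steps. Longest linear sequence: 12 steps (steps 1, 2, 5–12, 15, 16; the branch through steps 3 and 4 is of equal length).

**Steps most likely to fail**

Step 5. The donor-substituted cyclobutenone may open to the vinylketene only slowly at temperatures the siloxyalkyne tolerates, so that decomposition of the ynol ether, ketene dimerisation or O-acylation of the product phenol by the ketene could outrun the annulation. The fallback generates the same vinylketene at room temperature by a different route. It sets out from 3 and 9 and comes back at 10, which goes on to 14. Commercial ethyl (E)-3-ethoxybut-2-enoate (CCOC(C)=CC(=O)OCC) is iodinated at C2 (NIS, AcOH, then Et3N) to ethyl 3-ethoxy-2-iodobut-2-enoate F1. Sonogashira coupling with 3 gives ethyl 3-ethoxy-2-(3-methylbut-1-yn-1-yl)but-2-enoate F2. Saponification (LiOH, THF/H2O, careful acidification) gives 3-ethoxy-2-(3-methylbut-1-yn-1-yl)but-2-enoic acid F3, and oxalyl chloride with catalytic DMF gives 3-ethoxy-2-(3-methylbut-1-yn-1-yl)but-2-enoyl chloride F4. Slow addition of Et3N to F4 and 9 in toluene effects 1,4-dehydrochlorination to 10, which should be trapped by the ynol ether as it forms; brief warming then completes the electrocyclic sequence to 14.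

Step 10. The two ortho substituents (OTIPS and OEt) may shield the alkyne so that hydrosilylation stalls, or protodesilylation of the hindered vinylsilane may remain incomplete. The fallback sets out from 19 and comes back at 21. Lindlar semihydrogenation (H2, Pd/CaCO3/Pb, quinoline, EtOAc) gives 5-ethoxy-6-[(Z)-3-methylbut-1-en-1-yl]-8-(3-methylbut-2-en-1-yl)-7-(triisopropylsilyloxy)-4H-chromen-4-one F5. Thiyl-radical isomerisation (PhSSPh cat., hν, cyclohexane) should drive it to the less strained styrene, 5-ethoxy-6-[(E)-3-methylbut-1-en-1-yl]-8-(3-methylbut-2-en-1-yl)-7-(triisopropylsilyloxy)-4H-chromen-4-one F6. TBAF in THF then removes the silyl ether to give 21.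

Step 15. Transmetalation of the ortho-alkoxy, electron-rich boronic acid may be slow enough for protodeboronation to dominate, or facial selectivity on the 5-alkoxylated chromone may be poor. The fallback sets out from 23 and 26 and comes back at 29. Aqueous NaOH in EtOH opens 23 with loss of formate to 1-[2-hydroxy-4,6-bis(methoxymethoxy)-5-[(E)-3-methylbut-1-en-1-yl]-3-(3-methylbut-2-en-1-yl)phenyl]ethan-1-one F7. Formylation of 26 with DMF gives 2,4-bis(methoxymethoxy)benzaldehyde F8. Claisen–Schmidt condensation of F7 with F8 (KOH, EtOH) gives (E)-3-[2,4-bis(methoxymethoxy)phenyl]-1-[2-hydroxy-4,6-bis(methoxymethoxy)-5-[(E)-3-methylbut-1-en-1-yl]-3-(3-methylbut-2-en-1-yl)phenyl]prop-2-en-1-one F9. Oxa-Michael cyclisation through the only free phenol (NaOAc, EtOH, reflux) gives racemic 2-[2,4-bis(methoxymethoxy)phenyl]-5,7-bis(methoxymethoxy)-6-[(E)-3-methylbut-1-en-1-yl]-8-(3-methylbut-2-en-1-yl)chroman-4-one F10. Preparative HPLC on a chiral stationary phase separates the enantiomers, and the 2S enantiomer is 29.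

**Further compounds**
F1 | step 5 | ethyl 3-ethoxy-2-iodobut-2-enoate | CCOC(C)=C(I)C(=O)OCC
F2 | step 5 | ethyl 3-ethoxy-2-(3-methylbut-1-yn-1-yl)but-2-enoate | CCOC(C)=C(C#CC(C)C)C(=O)OCC
F3 | step 5 | 3-ethoxy-2-(3-methylbut-1-yn-1-yl)but-2-enoic acid | CCOC(C)=C(C#CC(C)C)C(=O)O
F4 | step 5 | 3-ethoxy-2-(3-methylbut-1-yn-1-yl)but-2-enoyl chloride | CCOC(C)=C(C#CC(C)C)C(=O)Cl
F5 | step 10 | 5-ethoxy-6-[(Z)-3-methylbut-1-en-1-yl]-8-(3-methylbut-2-en-1-yl)-7-(triisopropylsilyloxy)-4H-chromen-4-one | CCOc1c(/C=C\C(C)C)c(O[Si](C(C)C)(C(C)C)C(C)C)c(CC=C(C)C)c2occc(=O)c12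
F6 | step 10 | 5-ethoxy-6-[(E)-3-methylbut-1-en-1-yl]-8-(3-methylbut-2-en-1-yl)-7-(triisopropylsilyloxy)-4H-chromen-4-one | CCOc1c(/C=C/C(C)C)c(O[Si](C(C)C)(C(C)C)C(C)C)c(CC=C(C)C)c2occc(=O)c12
F7 | step 15 | 1-[2-hydroxy-4,6-bis(methoxymethoxy)-5-[(E)-3-methylbut-1-en-1-yl]-3-(3-methylbut-2-en-1-yl)phenyl]ethan-1-one | CC(=O)c1c(O)c(CC=C(C)C)c(OCOC)c(/C=C/C(C)C)c1OCOC
F8 | step 15 | 2,4-bis(methoxymethoxy)benzaldehyde | COCOc1ccc(C=O)c(OCOC)c1
F9 | step 15 | (E)-3-[2,4-bis(methoxymethoxy)phenyl]-1-[2-hydroxy-4,6-bis(methoxymethoxy)-5-[(E)-3-methylbut-1-en-1-yl]-3-(3-methylbut-2-en-1-yl)phenyl]prop-2-en-1-one | O=C(/C=C/c1ccc(OCOC)cc1OCOC)c1c(O)c(CC=C(C)C)c(OCOC)c(/C=C/C(C)C)c1OCOC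
F10 | step 15 | racemic 2-[2,4-bis(methoxymethoxy)phenyl]-5,7-bis(methoxymethoxy)-6-[(E)-3-methylbut-1-en-1-yl]-8-(3-methylbut-2-en-1-yl)chroman-4-one | CC(C)=CCc1c(OCOC)c(/C=C/C(C)C)c(OCOC)c2c1OC(c1ccc(OCOC)cc1OCOC)CC2=O
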